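**Retrosynthetic overview**

1. Target ⇒ chemoselective hydrogenation of the enone C=C of the corresponding E-chalcone ⇒ protecting-group-free Claisen–Schmidt union of 3-hydroxy-4-methoxy-5-prenylbenzaldehyde with 3'-prenyl-2',4',6'-trihydroxyacetophenone.
2. B-ring aldehyde ⇒ O4–CH3 bond: site-selective O-methylation of the more acidic 4-OH of 3,4-dihydroxy-5-prenylbenzaldehyde.
3. Key disconnection: the C5 prenyl group is traced back to an O4–C(CH3)2CH=CH2 bond, formed catalytically from 3,4-dihydroxybenzaldehyde and isoprene and relayed to C5 by an aromatic Claisen shift in the same flask.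
4. A-ring ketone ⇒ direct C-prenylation of 2',4',6'-trihydroxyacetophenone with prenyl bromide.
5. Rings: none is built. Both benzene rings are bought (B as protocatechualdehyde, A as phloroacetophenone) and joined last through the C3 chain.

Assumption: the target has no stereocentre and no stereogenic double bond, so it is made as the single achiral compound drawn; the only transient stereo-elements (racemic 4 and 10, E-alkene of 11) disappear before the end.

**Step 1**
Reactants: 1 3,4-dihydroxybenzaldehyde; 2 isoprene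
Product: 5 3,4-dihydroxy-5-(3-methylbut-2-enyl)benzaldehyde, via 3-hydroxy-4-(2-methylbut-3-en-2-yloxy)benzaldehyde 3 (not isolated), via 4-formyl-2-hydroxy-6-(3-methylbut-2-enyl)cyclohexa-2,4-dien-1-one 4 (not isolated)
Conditions: Pd2(dba)3 (2.5 mol %), DPEphos (6 mol %), isoprene (6 equiv), 1,4-dioxane, sealed tube, 110 °C, 18 h
Reagents that add atoms: none
Why: Proposed new method: Pd(0) and the more acidic 4-OH of 1 (para to CHO, pKa ≈ 7) give a Pd–H/phenoxide pair, Pd–H adds to isoprene to form the 1,1-dimethyl-π-allyl complex, and the phenoxide attacks its tertiary terminus (favoured by the wide-bite-angle diphosphine, which also blocks 2:1 telomerisation) to form the O4–C bond of ether 3 reversibly; only this tertiary ether undergoes aromatic Claisen [3,3] rearrangement at 110 °C, to the one free ortho carbon C5, and tautomerisation of dienone 4 makes the sequence irreversible, while the linear prenyl ether re-ionises back into the pool; the closest known reaction types are Pd-catalysed 1:1 hydroalkoxylation/hydroamination of 1,3-dienes, Pd-catalysed O-tert-prenylation of phenols with tertiary allylic carbonates, and the thermal Claisen rearrangement of 1,1-dimethylallyl aryl ethers.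

**Step 2**
Reactants: 5 3,4-dihydroxy-5-(3-methylbut-2-enyl)benzaldehyde
Product: 6 3-hydroxy-4-methoxy-5-(3-methylbut-2-enyl)benzaldehyde
Conditions: MeI (1.1 equiv), Li2CO3 (1.2 equiv), DMF, 40 °C, 16 h
Reagents that add atoms: iodomethane, CI
Why: Williamson O-methylation in which the weak base ionises only the 4-OH (para to CHO, more acidic than the 3-OH; compare vanillin pKa 7.4 with isovanillin 8.9), the same selectivity as the established 4-O-alkylation of 3,4-dihydroxybenzaldehydes.

**Step 3**
Reactants: 7 2',4',6'-trihydroxyacetophenone; 8 prenyl bromide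
Product: 9 1-[2,4,6-trihydroxy-3-(3-methylbut-2-enyl)phenyl]ethanone
Conditions: 10 % aq KOH (1.0 equiv), prenyl bromide (0.9 equiv, slow addition), 0 °C to rt, 3 h; then dilute HCl
Reagents that add atoms: none
Why: Direct C-prenylation of an acylphloroglucinol: the hydrated, enolate-like phenoxide reacts with the soft allylic bromide at ring carbon (C3 and C5 are equivalent), and a deficit of bromide limits di-prenylation (a known reaction of moderate yield, run on the cheapest material).

**Step 4**
Reactants: 6 3-hydroxy-4-methoxy-5-(3-methylbut-2-enyl)benzaldehyde; 9 1-[2,4,6-trihydroxy-3-(3-methylbut-2-enyl)phenyl]ethanone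
Product: 11 (E)-3,2',4',6'-tetrahydroxy-4-methoxy-3',5-diprenylchalcone, via β-hydroxy ketone aldol adduct 10 (not isolated)
Conditions: 50 % aq KOH (20 equiv), EtOH, Ar, 0 °C to rt, 48–72 h; then 1 M HCl to pH 4 at 0 °C, fast EtOAc extraction, crude used at once
Reagents that add atoms: none
Why: Claisen–Schmidt crossed aldol condensation (E1cB dehydration gives the E-enone): the aldehyde has no α-hydrogen and its 3-phenoxide is meta to CHO so it stays electrophilic, and in strong base the product rests as the open-chain chalcone polyphenolate, with cold acidification keeping it from closing to a flavanone.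

**Step 5**
Reactants: 11 (E)-3,2',4',6'-tetrahydroxy-4-methoxy-3',5-diprenylchalcone
Product: 12 3,2',4',6'-tetrahydroxy-4-methoxy-3',5-diprenyldihydrochalcone
Conditions: H2 (1 atm), RhCl(PPh3)3 (10 mol %), degassed THF, rt, 12–24 h
Reagents that add atoms: none
Why: Homogeneous hydrogenation with Wilkinson's catalyst reduces the 1,2-disubstituted conjugated C=C, whereas the two trisubstituted prenyl alkenes are essentially inert to this catalyst at 1 atm; the neutral aprotic medium avoids flavanone closure, and no stereocentre is created.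

**Compound list**

1 | 3,4-dihydroxybenzaldehyde (protocatechualdehyde) | O=Cc1ccc(O)c(O)c1 | starting material
2 | isoprene (2-methylbuta-1,3-diene) | C=CC(C)=C | starting material
3 | 3-hydroxy-4-(2-methylbut-3-en-2-yloxy)benzaldehyde | C=CC(C)(C)Oc1ccc(C=O)cc1O | intermediate (not isolated)
4 | 4-formyl-2-hydroxy-6-(3-methylbut-2-enyl)cyclohexa-2,4-dien-1-one (racemic, transient) | CC(C)=CCC1C=C(C=O)C=C(O)C1=O | intermediate (not isolated)
5 | 3,4-dihydroxy-5-(3-methylbut-2-enyl)benzaldehyde | CC(C)=CCc1cc(C=O)cc(O)c1O | intermediate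
6 | 3-hydroxy-4-methoxy-5-(3-methylbut-2-enyl)benzaldehyde | COc1c(O)cc(C=O)cc1CC=C(C)C | intermediate
7 | 2',4',6'-trihydroxyacetophenone, 1-(2,4,6-trihydroxyphenyl)ethanone | CC(=O)c1c(O)cc(O)cc1O | starting material
8 | prenyl bromide (1-bromo-3-methylbut-2-ene) | CC(C)=CCBr | starting material
9 | 1-[2,4,6-trihydroxy-3-(3-methylbut-2-enyl)phenyl]ethanone | CC(=O)c1c(O)cc(O)c(CC=C(C)C)c1O | intermediate
10 | 3-hydroxy-3-[3-hydroxy-4-methoxy-5-(3-methylbut-2-enyl)phenyl]-1-[2,4,6-trihydroxy-3-(3-methylbut-2-enyl)phenyl]propan-1-one (racemic aldol adduct) | COc1c(O)cc(C(O)CC(=O)c2c(O)cc(O)c(CC=C(C)C)c2O)cc1CC=C(C)C | intermediate (not isolated)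
11 | (E)-3-[3-hydroxy-4-methoxy-5-(3-methylbut-2-enyl)phenyl]-1-[2,4,6-trihydroxy-3-(3-methylbut-2-enyl)phenyl]prop-2-en-1-one | COc1c(O)cc(/C=C/C(=O)c2c(O)cc(O)c(CC=C(C)C)c2O)cc1CC=C(C)C | intermediate
12 | 3,2',4',6'-tetrahydroxy-4-methoxy-3',5-diprenyldihydrochalcone | COc1c(O)cc(CCC(=O)c2c(O)cc(O)c(CC=C(C)C)c2O)cc1CC=C(C)C | target

**Totals and risks**

Total step count: 5 (steps 1–2 on the B-ring branch, step 3 on the A-ring branch, steps 4–5 after the union).
Longest linear sequence: 4 steps (1, 2, 4, 5).

Three steps most likely to fail: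

Step 1 (proposed new reaction). Risks are telomerisation of isoprene, Pd–H addition in the other sense (giving the 2-methylbut-2-enyl isomer), and reaction at O3. Fallback with known chemistry, setting out from 1 and coming back at 5: 1 is alkylated at the 4-OH with commercial 3-chloro-3-methylbut-1-yne (K2CO3 1.1 equiv, KI, cat. CuI, acetone, 50 °C) to give 3-hydroxy-4-(2-methylbut-3-yn-2-yloxy)benzaldehyde F1. Lindlar semihydrogenation (H2, Pd/CaCO3–Pb, quinoline, EtOAc) turns the alkyne into the tertiary allyl ether 3, which is isolated this time. Heating 3 without metal (DMF or N,N-diethylaniline, 120–130 °C) gives the same Claisen product 5.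

Step 4 (aldol on the unprotected polyphenols). Risks are slow enolisation of the polyanion and partial flavanone closure on work-up. Fallback, setting out from 9 (with 6) and coming back at 12: 9 is protected with MOMCl/K2CO3 in acetone to give 1-[2-hydroxy-4,6-bis(methoxymethoxy)-3-(3-methylbut-2-enyl)phenyl]ethanone F2. Standard Claisen–Schmidt condensation of this with 6 (KOH, EtOH/H2O, rt) gives (E)-3-[3-hydroxy-4-methoxy-5-(3-methylbut-2-enyl)phenyl]-1-[2-hydroxy-4,6-bis(methoxymethoxy)-3-(3-methylbut-2-enyl)phenyl]prop-2-en-1-one F3. Hydrogenation as in step 5 gives 3-[3-hydroxy-4-methoxy-5-(3-methylbut-2-enyl)phenyl]-1-[2-hydroxy-4,6-bis(methoxymethoxy)-3-(3-methylbut-2-enyl)phenyl]propan-1-one F4. Brief treatment with 3 M HCl in MeOH (rt to 40 °C) removes both acetals to give 12; reducing before deprotection means no acid ever meets a 2',6'-dihydroxychalcone.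

Step 5 (chemoselective hydrogenation). Risks are slow turnover on the chelating polyphenol, flavanone closure during the run, and some prenyl reduction. Fallback, setting out from 11 and coming back at 12: 11 is silylated with TBSOTf/2,6-lutidine (CH2Cl2, −78 to 0 °C) to give (E)-3-[3-(tert-butyldimethylsilyloxy)-4-methoxy-5-(3-methylbut-2-enyl)phenyl]-1-[2,4,6-tris(tert-butyldimethylsilyloxy)-3-(3-methylbut-2-enyl)phenyl]prop-2-en-1-one F5, which cannot cyclise. Copper hydride conjugate reduction (Stryker's reagent, toluene with a little water, rt), which does not touch isolated alkenes, gives 3-[3-(tert-butyldimethylsilyloxy)-4-methoxy-5-(3-methylbut-2-enyl)phenyl]-1-[2,4,6-tris(tert-butyldimethylsilyloxy)-3-(3-methylbut-2-enyl)phenyl]propan-1-one F6. HF·pyridine in THF (0 °C to rt) removes the four silyl groups to give 12.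

**Further compounds**

F1 | step 1 | 3-hydroxy-4-(2-methylbut-3-yn-2-yloxy)benzaldehyde | C#CC(C)(C)Oc1ccc(C=O)cc1O
F2 | step 4 | 1-[2-hydroxy-4,6-bis(methoxymethoxy)-3-(3-methylbut-2-enyl)phenyl]ethanone | CC(=O)c1c(O)c(CC=C(C)C)c(OCOC)cc1OCOC
F3 | step 4 | (E)-3-[3-hydroxy-4-methoxy-5-(3-methylbut-2-enyl)phenyl]-1-[2-hydroxy-4,6-bis(methoxymethoxy)-3-(3-methylbut-2-enyl)phenyl]prop-2-en-1-one | COc1c(O)cc(/C=C/C(=O)c2c(O)c(CC=C(C)C)c(OCOC)cc2OCOC)cc1CC=C(C)C
F4 | step 4 | 3-[3-hydroxy-4-methoxy-5-(3-methylbut-2-enyl)phenyl]-1-[2-hydroxy-4,6-bis(methoxymethoxy)-3-(3-methylbut-2-enyl)phenyl]propan-1-one | COc1c(O)cc(CCC(=O)c2c(O)c(CC=C(C)C)c(OCOC)cc2OCOC)cc1CC=C(C)C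
F5 | step 5 | (E)-3-[3-(tert-butyldimethylsilyloxy)-4-methoxy-5-(3-methylbut-2-enyl)phenyl]-1-[2,4,6-tris(tert-butyldimethylsilyloxy)-3-(3-methylbut-2-enyl)phenyl]prop-2-en-1-one | COc1c(O[Si](C)(C)C(C)(C)C)cc(/C=C/C(=O)c2c(O[Si](C)(C)C(C)(C)C)cc(O[Si](C)(C)C(C)(C)C)c(CC=C(C)C)c2O[Si](C)(C)C(C)(C)C)cc1CC=C(C)C
F6 | step 5 | 3-[3-(tert-butyldimethylsilyloxy)-4-methoxy-5-(3-methylbut-2-enyl)phenyl]-1-[2,4,6-tris(tert-butyldimethylsilyloxy)-3-(3-methylbut-2-enyl)phenyl]propan-1-one | COc1c(O[Si](C)(C)C(C)(C)C)cc(CCC(=O)c2c(O[Si](C)(C)C(C)(C)C)cc(O[Si](C)(C)C(C)(C)C)c(CC=C(C)C)c2O[Si](C)(C)C(C)(C)C)cc1CC=C(C)C
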